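The route rests on cutting ring A at two neighbouring bonds, the diaryl ether bond C6–O and the C1–CO2H bond. Ring A carries OMe, CO2H and OAr on the contiguous carbons C2, C1 and C6, the pattern left when a nucleophile adds to a 3-methoxybenzyne remote from OMe and the anion next to OMe is trapped. One operation thus unites the ring-B phenoxide, the aryne and CO2, forming the C–O and C–C bonds regioselectively. The precursor is a 2-silylaryl triflate bearing OMe and the silyl-protected (S)-carbinol chain; its partner is a phenol whose second hydroxyl is allylated and whose aldehyde is a dioxolane.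

Key step: step 12

Remark: the carbinol centre is (S) in the target and from compound 7 onward; because Friedel–Crafts acylation of 3-methoxyphenol is not reliably para-selective, ring A starts from 4-bromo-3-methoxyphenol, which is assumed to be commercially available, as is 3-bromo-2-methoxyphenol used in one fallback.

Step 1
Reactants: 1 isovaleryl chloride
Product: 2 N-methoxy-N,3-dimethylbutanamide
Conditions: MeNH(OMe)·HCl, Et3N, CH2Cl2, 0 °C to rt
Reagents that add atoms: N,O-dimethylhydroxylamine hydrochloride, CNOC.Cl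
Why: N-acylation of the hydroxylamine by the acid chloride (Weinreb amide formation) is fast and gives an acyl donor that stops at the ketone stage in step 2.

Step 2
Reactants: 3 4-bromo-3-methoxyphenol; 2 N-methoxy-N,3-dimethylbutanamide
Product: 5 1-(4-hydroxy-2-methoxyphenyl)-3-methylbutan-1-one, via lithium 4-lithio-3-methoxyphenoxide 4 (not isolated)
Conditions: n-BuLi (2.2 equiv), THF, −78 to −40 °C; then 2, −78 to 0 °C; aq. NH4Cl
Reagents that add atoms: none
Why: One equivalent of n-BuLi deprotonates the phenol and the second effects bromine–lithium exchange, and the aryllithium adds once to the amide through a chelated tetrahedral adduct (Weinreb ketone synthesis), so the acyl group sits unambiguously para to OH and ortho to OMe.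

Step 3
Reactants: 5 1-(4-hydroxy-2-methoxyphenyl)-3-methylbutan-1-one
Product: 6 3-methoxy-4-(3-methylbutanoyl)phenyl N-isopropylcarbamate
Conditions: i-PrNCO, Et3N (cat.), CH2Cl2, rt
Reagents that add atoms: isopropyl isocyanate, CC(C)N=C=O
Why: Base-catalysed addition of a phenol to an isocyanate (carbamoylation) protects the phenol for steps 4 and 5 and installs the group that directs metalation in step 6.

Step 4
Reactants: 6 3-methoxy-4-(3-methylbutanoyl)phenyl N-isopropylcarbamate
Product: 7 4-[(1S)-1-hydroxy-3-methylbutyl]-3-methoxyphenyl N-isopropylcarbamate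
Conditions: (R)-Me-CBS (0.2 equiv), BH3·SMe2, THF, −20 °C; MeOH, then aq. NH4Cl
Reagents that add atoms: none
Why: Corey–Bakshi–Shibata reduction, in which the aryl group takes the large-substituent position on the (R)-oxazaborolidine–borane complex and hydride is delivered to the Re face of the ketone, should set the only stereocentre as (S).

Step 5
Reactants: 7 4-[(1S)-1-hydroxy-3-methylbutyl]-3-methoxyphenyl N-isopropylcarbamate
Product: 8 3-methoxy-4-[(1S)-3-methyl-1-(triisopropylsilyloxy)butyl]phenyl N-isopropylcarbamate
Conditions: TIPSOTf, 2,6-lutidine, CH2Cl2, −78 to 0 °C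
Reagents that add atoms: triisopropylsilyl trifluoromethanesulfonate, CC(C)[Si](C(C)C)(C(C)C)OS(=O)(=O)C(F)(F)F
Why: O-Silylation with a silyl triflate and a hindered pyridine base breaks no bond at the stereocentre and gives an ether that should survive butyllithium, amine bases and fluoride at room temperature.

Step 6
Reactants: 8 3-methoxy-4-[(1S)-3-methyl-1-(triisopropylsilyloxy)butyl]phenyl N-isopropylcarbamate
Product: 12 3-methoxy-4-[(1S)-3-methyl-1-(triisopropylsilyloxy)butyl]-2-(trimethylsilyl)phenyl N-isopropylcarbamate, via N-silyl carbamate 9 (not isolated), via 2-lithio N-silyl carbamate 10 (not isolated), via N,2-bis(trimethylsilyl) carbamate 11 (not isolated)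
Conditions: TMSOTf, TMEDA, Et2O, 0 °C to rt; n-BuLi (2 equiv), TMEDA, −78 °C; TMSCl, −78 °C to rt; aq. NH4Cl
Reagents that add atoms: chlorotrimethylsilane, C[Si](C)(C)Cl
Why: Directed ortho-metalation of the carbamate, N-silylated in the flask, should occur at C2, where carbamate oxygen and methoxy group cooperate, and the aryllithium is quenched by the chlorosilane before work-up removes the N-silyl group.

Step 7
Reactants: 12 3-methoxy-4-[(1S)-3-methyl-1-(triisopropylsilyloxy)butyl]-2-(trimethylsilyl)phenyl N-isopropylcarbamate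
Product: 14 3-methoxy-4-[(1S)-3-methyl-1-(triisopropylsilyloxy)butyl]-2-(trimethylsilyl)phenyl trifluoromethanesulfonate, via 2-silylphenol 13 (not isolated)
Conditions: Et2NH, DBU, MeCN, 40 °C; then PhNTf2, rt
Reagents that add atoms: N-phenylbis(trifluoromethanesulfonimide), O=S(=O)(N(c1ccccc1)S(=O)(=O)C(F)(F)F)C(F)(F)F
Why: Base-induced E1cB loss of isopropyl isocyanate (trapped by diethylamine as a urea) frees the phenoxide without acid, which spares the aryl C–Si bond, and O-sulfonylation by the mild triflyl donor follows in the same pot.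

Step 8
Reactants: 15 2-methoxy-4-methylphenol (creosol)
Product: 16 2-hydroxy-3-methoxy-5-methylbenzaldehyde
Conditions: hexamethylenetetramine, TFA, reflux; then 3 M aq. HCl, rt
Reagents that add atoms: hexamethylenetetramine, C1N2CN3CN1CN(C2)C3; water, O
Why: Duff formylation places the formyl group ortho to the free hydroxyl because the para position is blocked by the methyl group, and acid hydrolysis of the iminium releases the aldehyde.

Step 9
Reactants: 16 2-hydroxy-3-methoxy-5-methylbenzaldehyde
Product: 17 2,3-dihydroxy-5-methylbenzaldehyde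
Conditions: BBr3, CH2Cl2, −78 °C to rt; H2O
Reagents that add atoms: none
Why: Lewis acid-mediated cleavage of the aryl methyl ether (boron complexation, then bromide attack on the methyl group) is standard for guaiacol-type aldehydes, and the aldehyde should survive at low temperature.

Step 10
Reactants: 17 2,3-dihydroxy-5-methylbenzaldehyde
Product: 19 3-(allyloxy)-2-hydroxy-5-methylbenzaldehyde, via disodium catecholate 18 (not isolated)
Conditions: NaH (2.2 equiv), DMSO, rt; allyl bromide (1.0 equiv), rt; dilute HCl
Reagents that add atoms: allyl bromide, C=CCBr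
Why: Williamson etherification of the dianion should be regioselective, because the 2-oxide is delocalised into the aldehyde and the more basic 3-oxide is the one alkylated by a single equivalent of halide.

Step 11
Reactants: 19 3-(allyloxy)-2-hydroxy-5-methylbenzaldehyde
Product: 20 2-(allyloxy)-6-(1,3-dioxolan-2-yl)-4-methylphenol
Conditions: ethylene glycol, p-TsOH (cat.), toluene, reflux, Dean–Stark; NaHCO3 quench
Reagents that add atoms: ethylene glycol, OCCO
Why: Acid-catalysed acetalisation driven by azeotropic removal of water masks the aldehyde, which would otherwise intercept the aryl anion of step 12, and the temperature is far below that of an aromatic Claisen rearrangement.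

Step 12
Reactants: 14 3-methoxy-4-[(1S)-3-methyl-1-(triisopropylsilyloxy)butyl]-2-(trimethylsilyl)phenyl trifluoromethanesulfonate; 20 2-(allyloxy)-6-(1,3-dioxolan-2-yl)-4-methylphenol; 21 carbon dioxide
Product: 24 6-[2-(allyloxy)-6-(1,3-dioxolan-2-yl)-4-methylphenoxy]-2-methoxy-3-[(1S)-3-methyl-1-(triisopropylsilyloxy)butyl]benzoic acid, via potassium phenoxide 22 (not isolated), via aryne 23 (not isolated)
Conditions: 20 (1.5 equiv), KH (1.5 equiv), THF, 0 °C; then 14, KF, 18-crown-6, CO2 (1 atm), THF, 0 °C to rt; cold dilute HCl to pH 3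
Reagents that add atoms: none
Why: Proposed new method: fluoride attacks silicon in 14 and triflate leaves, giving aryne 23, whose triple bond is polarised by the inductively withdrawing C3 methoxy group so that phenoxide 22 adds at C1 and the charge develops at C2 beside the C–O dipole, where the aryl anion adds to CO2 to give the carboxylate. The closest known reactions are the three-component coupling of arynes, amines and CO2 to anthranilic acids and the fluoride-mediated O-arylation of phenols with 2-silylaryl triflates, which the step merges by using an anionic oxygen nucleophile under CO2. No ring is closed and no stereocentre is formed, and the remote (S)-carbinol is protected as a silyl ether that should resist fluoride at this temperature. The step needs regioselectivity, secured by the 3-methoxy group (C–O bond meta to OMe, C–C bond ortho to it), and carboxylation in preference to protonation, secured by a preformed potassium phenoxide, the absence of any O–H or N–H, THF in place of acetonitrile and a CO2-saturated solution. The doubly ortho-substituted phenoxide should be tolerated because C1 of the aryne is a small, highly reactive electrophile with only hydrogen on its other side, and the dioxolane keeps the aryl anion from closing onto the aldehyde.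

Step 13
Reactants: 24 6-[2-(allyloxy)-6-(1,3-dioxolan-2-yl)-4-methylphenoxy]-2-methoxy-3-[(1S)-3-methyl-1-(triisopropylsilyloxy)butyl]benzoic acid
Product: 25 6-[2-(1,3-dioxolan-2-yl)-6-hydroxy-4-methylphenoxy]-2-methoxy-3-[(1S)-3-methyl-1-(triisopropylsilyloxy)butyl]benzoic acid
Conditions: Pd(PPh3)4 (cat.), morpholine, THF, rt; pH 4 buffer
Reagents that add atoms: none
Why: Tsuji–Trost-type deallylation, in which Pd(0) ionises the aryl allyl ether and morpholine captures the π-allyl complex, should leave silyl ether, acetal and acid untouched.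

Step 14
Reactants: 25 6-[2-(1,3-dioxolan-2-yl)-6-hydroxy-4-methylphenoxy]-2-methoxy-3-[(1S)-3-methyl-1-(triisopropylsilyloxy)butyl]benzoic acid
Product: 27 tenellic acid B, via hydroxy acetal 26 (not isolated)
Conditions: TBAF, THF, rt to 45 °C; then 1 M aq. HCl to pH 2, 0 °C to rt
Reagents that add atoms: water, O
Why: Fluoride cleaves the Si–O bond without touching the C–O bond of the stereocentre, and brief dilute-acid acetal hydrolysis of the electron-rich aryl dioxolane should be much faster than ionisation of the benzylic alcohol, so the (S)-configuration is kept.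

Compound list
1 | isovaleryl chloride | CC(C)CC(=O)Cl | starting material
2 | N-methoxy-N,3-dimethylbutanamide | CC(C)CC(=O)N(C)OC | intermediate
3 | 4-bromo-3-methoxyphenol | COc1cc(O)ccc1Br | starting material
4 | lithium 4-lithio-3-methoxyphenoxide | COc1cc(O[Li])ccc1[Li] | intermediate
5 | 1-(4-hydroxy-2-methoxyphenyl)-3-methylbutan-1-one | COc1cc(O)ccc1C(=O)CC(C)C | intermediate
6 | 3-methoxy-4-(3-methylbutanoyl)phenyl N-isopropylcarbamate | COc1cc(OC(=O)NC(C)C)ccc1C(=O)CC(C)C | intermediate
7 | 4-[(1S)-1-hydroxy-3-methylbutyl]-3-methoxyphenyl N-isopropylcarbamate | COc1cc(OC(=O)NC(C)C)ccc1[C@@H](O)CC(C)C | intermediate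
8 | 3-methoxy-4-[(1S)-3-methyl-1-(triisopropylsilyloxy)butyl]phenyl N-isopropylcarbamate | COc1cc(OC(=O)NC(C)C)ccc1[C@@H](O[Si](C(C)C)(C(C)C)C(C)C)CC(C)C | intermediate
9 | 3-methoxy-4-[(1S)-3-methyl-1-(triisopropylsilyloxy)butyl]phenyl N-isopropyl-N-(trimethylsilyl)carbamate | COc1cc(OC(=O)N(C(C)C)[Si](C)(C)C)ccc1[C@@H](O[Si](C(C)C)(C(C)C)C(C)C)CC(C)C | intermediate
10 | 2-lithio-3-methoxy-4-[(1S)-3-methyl-1-(triisopropylsilyloxy)butyl]phenyl N-isopropyl-N-(trimethylsilyl)carbamate | COc1c([Li])c(OC(=O)N(C(C)C)[Si](C)(C)C)ccc1[C@@H](O[Si](C(C)C)(C(C)C)C(C)C)CC(C)C | intermediate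
11 | 3-methoxy-4-[(1S)-3-methyl-1-(triisopropylsilyloxy)butyl]-2-(trimethylsilyl)phenyl N-isopropyl-N-(trimethylsilyl)carbamate | COc1c([Si](C)(C)C)c(OC(=O)N(C(C)C)[Si](C)(C)C)ccc1[C@@H](O[Si](C(C)C)(C(C)C)C(C)C)CC(C)C | intermediate
12 | 3-methoxy-4-[(1S)-3-methyl-1-(triisopropylsilyloxy)butyl]-2-(trimethylsilyl)phenyl N-isopropylcarbamate | COc1c([Si](C)(C)C)c(OC(=O)NC(C)C)ccc1[C@@H](O[Si](C(C)C)(C(C)C)C(C)C)CC(C)C | intermediate
13 | 3-methoxy-4-[(1S)-3-methyl-1-(triisopropylsilyloxy)butyl]-2-(trimethylsilyl)phenol | COc1c([Si](C)(C)C)c(O)ccc1[C@@H](O[Si](C(C)C)(C(C)C)C(C)C)CC(C)C | intermediate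
14 | 3-methoxy-4-[(1S)-3-methyl-1-(triisopropylsilyloxy)butyl]-2-(trimethylsilyl)phenyl trifluoromethanesulfonate | COc1c([C@@H](O[Si](C(C)C)(C(C)C)C(C)C)CC(C)C)ccc(OS(=O)(=O)C(F)(F)F)c1[Si](C)(C)C | intermediate
15 | 2-methoxy-4-methylphenol (creosol) | COc1cc(C)ccc1O | starting material
16 | 2-hydroxy-3-methoxy-5-methylbenzaldehyde | COc1cc(C)cc(C=O)c1O | intermediate
17 | 2,3-dihydroxy-5-methylbenzaldehyde | Cc1cc(O)c(O)c(C=O)c1 | intermediate
18 | disodium 3-formyl-5-methylbenzene-1,2-diolate | Cc1cc([O-])c([O-])c(C=O)c1.[Na+].[Na+] | intermediate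
19 | 3-(allyloxy)-2-hydroxy-5-methylbenzaldehyde | C=CCOc1cc(C)cc(C=O)c1O | intermediate
20 | 2-(allyloxy)-6-(1,3-dioxolan-2-yl)-4-methylphenol | Oc1c(OCC=C)cc(C)cc1C1OCCO1 | intermediate
21 | carbon dioxide | O=C=O | starting material
22 | potassium 2-(allyloxy)-6-(1,3-dioxolan-2-yl)-4-methylphenoxide | [K+].[O-]c1c(OCC=C)cc(C)cc1C1OCCO1 | intermediate
23 | 3-methoxy-4-[(1S)-3-methyl-1-(triisopropylsilyloxy)butyl]benzyne (1,2-didehydrobenzene) | COC1=C([C@@H](O[Si](C(C)C)(C(C)C)C(C)C)CC(C)C)C=CC#C1 | intermediate
24 | 6-[2-(allyloxy)-6-(1,3-dioxolan-2-yl)-4-methylphenoxy]-2-methoxy-3-[(1S)-3-methyl-1-(triisopropylsilyloxy)butyl]benzoic acid | COc1c([C@@H](O[Si](C(C)C)(C(C)C)C(C)C)CC(C)C)ccc(Oc2c(OCC=C)cc(C)cc2C2OCCO2)c1C(=O)O | intermediate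
25 | 6-[2-(1,3-dioxolan-2-yl)-6-hydroxy-4-methylphenoxy]-2-methoxy-3-[(1S)-3-methyl-1-(triisopropylsilyloxy)butyl]benzoic acid | COc1c([C@@H](O[Si](C(C)C)(C(C)C)C(C)C)CC(C)C)ccc(Oc2c(O)cc(C)cc2C2OCCO2)c1C(=O)O | intermediate
26 | 6-[2-(1,3-dioxolan-2-yl)-6-hydroxy-4-methylphenoxy]-3-[(1S)-1-hydroxy-3-methylbutyl]-2-methoxybenzoic acid | COc1c([C@@H](O)CC(C)C)ccc(Oc2c(O)cc(C)cc2C2OCCO2)c1C(=O)O | intermediate
27 | tenellic acid B, 6-(2-formyl-6-hydroxy-4-methylphenoxy)-3-[(1S)-1-hydroxy-3-methylbutyl]-2-methoxybenzoic acid | COc1c([C@@H](O)CC(C)C)ccc(Oc2c(O)cc(C)cc2C=O)c1C(=O)O | target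

Total step count: 14. Longest linear sequence: 10 steps (steps 1–7, then 12–14).

Steps most likely to fail

Step 12. The aryl anion may be protonated before it meets CO2. The phenoxide may also be held back as its carbonate under CO2, so that aryne generation outruns O-arylation or the carbonate oxygen arylates instead. The fallback separates the two bond formations with known reactions and sets out from 14 and 20. Fluoride-mediated O-arylation without CO2 (CsF, MeCN, rt) should give, with the same regiochemistry and protonation at C2, the diaryl ether 2-[3-(allyloxy)-2-{3-methoxy-4-[(1S)-3-methyl-1-(triisopropylsilyloxy)butyl]phenoxy}-5-methylphenyl]-1,3-dioxolane F1. Palladium(0)/morpholine deallylation, which removes the base-sensitive allylic protons, should then give the phenol 3-(1,3-dioxolan-2-yl)-2-{3-methoxy-4-[(1S)-3-methyl-1-(triisopropylsilyloxy)butyl]phenoxy}-5-methylphenol F2. Treatment with n-BuLi (2.2 equiv)/TMEDA in THF at low temperature should deprotonate the phenol and then lithiate the ring-A C–H flanked by OMe and OAr (directed ortho-metalation). Quenching with CO2 and mild acid work-up returns to the route at 25, after which step 14 follows.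

Step 6. Metalation at the crowded C2, next to a methoxy group that is itself flanked by the bulky side chain, may be slow enough for lithiation at C6 or deprotonation of the benzylic C–H to compete. The fallback makes a positional isomer of the aryne precursor in which the carbamate has only one free ortho position. It sets out from 2 and commercial 3-bromo-2-methoxyphenol and repeats the operations of steps 2–5:
- The dianion adds to 2 to give 1-(3-hydroxy-2-methoxyphenyl)-3-methylbutan-1-one F3.
- Carbamoylation gives 2-methoxy-3-(3-methylbutanoyl)phenyl N-isopropylcarbamate F4.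
- Reduction with the (R)-oxazaborolidine gives 3-[(1S)-1-hydroxy-3-methylbutyl]-2-methoxyphenyl N-isopropylcarbamate F5.
- Silylation gives 2-methoxy-3-[(1S)-3-methyl-1-(triisopropylsilyloxy)butyl]phenyl N-isopropylcarbamate F6.

Directed silylation as in step 6 can then only occur at C6 and should give 2-methoxy-3-[(1S)-3-methyl-1-(triisopropylsilyloxy)butyl]-6-(trimethylsilyl)phenyl N-isopropylcarbamate F7. Carbamate cleavage and triflation as in step 7 should give 2-methoxy-3-[(1S)-3-methyl-1-(triisopropylsilyloxy)butyl]-6-(trimethylsilyl)phenyl trifluoromethanesulfonate F8. F8 has silicon and triflate exchanged relative to 14 but eliminates to the same aryne 23, so it re-enters under the conditions of step 12 and comes back to the route at 24.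

Step 14. The free benzylic alcohol, activated by the ortho methoxy and para aryloxy groups, may ionise in acid during acetal hydrolysis, with erosion of configuration or elimination. Desilylation of the hindered ether may also stall. The fallback reverses the order so that the carbinol is never free in acid. From 25, pyridinium p-toluenesulfonate in acetone–water should unmask the aldehyde while the silyl ether is still in place, giving 6-(2-formyl-6-hydroxy-4-methylphenoxy)-2-methoxy-3-[(1S)-3-methyl-1-(triisopropylsilyloxy)butyl]benzoic acid F9. Desilylation with fluoride buffered by acetic acid (TBAF/AcOH, THF) then comes back to the route at 27.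

Further compounds
F1 | step 12 | 2-[3-(allyloxy)-2-{3-methoxy-4-[(1S)-3-methyl-1-(triisopropylsilyloxy)butyl]phenoxy}-5-methylphenyl]-1,3-dioxolane | COc1cc(Oc2c(OCC=C)cc(C)cc2C2OCCO2)ccc1[C@@H](O[Si](C(C)C)(C(C)C)C(C)C)CC(C)C
F2 | step 12 | 3-(1,3-dioxolan-2-yl)-2-{3-methoxy-4-[(1S)-3-methyl-1-(triisopropylsilyloxy)butyl]phenoxy}-5-methylphenol | COc1cc(Oc2c(O)cc(C)cc2C2OCCO2)ccc1[C@@H](O[Si](C(C)C)(C(C)C)C(C)C)CC(C)C
F3 | step 6 | 1-(3-hydroxy-2-methoxyphenyl)-3-methylbutan-1-one | COc1c(O)cccc1C(=O)CC(C)C
F4 | step 6 | 2-methoxy-3-(3-methylbutanoyl)phenyl N-isopropylcarbamate | COc1c(OC(=O)NC(C)C)cccc1C(=O)CC(C)C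
F5 | step 6 | 3-[(1S)-1-hydroxy-3-methylbutyl]-2-methoxyphenyl N-isopropylcarbamate | COc1c(OC(=O)NC(C)C)cccc1[C@@H](O)CC(C)C
F6 | step 6 | 2-methoxy-3-[(1S)-3-methyl-1-(triisopropylsilyloxy)butyl]phenyl N-isopropylcarbamate | COc1c(OC(=O)NC(C)C)cccc1[C@@H](O[Si](C(C)C)(C(C)C)C(C)C)CC(C)C
F7 | step 6 | 2-methoxy-3-[(1S)-3-methyl-1-(triisopropylsilyloxy)butyl]-6-(trimethylsilyl)phenyl N-isopropylcarbamate | COc1c(OC(=O)NC(C)C)c([Si](C)(C)C)ccc1[C@@H](O[Si](C(C)C)(C(C)C)C(C)C)CC(C)C
F8 | step 6 | 2-methoxy-3-[(1S)-3-methyl-1-(triisopropylsilyloxy)butyl]-6-(trimethylsilyl)phenyl trifluoromethanesulfonate | COc1c(OS(=O)(=O)C(F)(F)F)c([Si](C)(C)C)ccc1[C@@H](O[Si](C(C)C)(C(C)C)C(C)C)CC(C)C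
F9 | step 14 | 6-(2-formyl-6-hydroxy-4-methylphenoxy)-2-methoxy-3-[(1S)-3-methyl-1-(triisopropylsilyloxy)butyl]benzoic acid | COc1c([C@@H](O[Si](C(C)C)(C(C)C)C(C)C)CC(C)C)ccc(Oc2c(O)cc(C)cc2C=O)c1C(=O)O
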